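**Plan**
- Retrosynthesis: the cyclohexene is cut at C1–C2 (aroyl-bearing carbon to prenyl-bearing carbon). In the precursor C1 is bonded to C4 instead, a 1-aroyl-2-alkenyl-4-phenylcyclobutane. Its ring is cut into the chalcone C=C and the vinyl group of methyl vinyl ketone; the side-chain alkene is cut at C3–CH3 and at the prenyl CH2–CH2 bond; the chalcone is cut at its enone.
- Forward: aryl ketone → chalcone → four-membered ring (photoredox [2+2]) → side chain grown on the acetyl group → phenols unmasked → the cyclobutane takes in the two alkene carbons and becomes the cyclohexene in the last step.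
- Stereochemistry: the benzylic carbon comes from the chiral europium Lewis acid in the [2+2]; C1 and C2 are relayed from it, and from the E alkene, in the ring expansion.
- Enabling feature: the cyclobutane bond between the aroyl-bearing and the dienyl-bearing carbon is at once alpha to a ketone that the ortho phenol holds in a six-membered metal chelate and allylic to the trisubstituted alkene, so it can heterolyse and reclose at the far allyl terminus.

Key step: step 9

Assumption: ketone 1 is bought (it is otherwise one Friedel–Crafts acetylation from 3,4,5-trimethoxyphenol), and the ligand antipode in step 4 is the one that delivers the R benzylic carbon.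

**Step 1**
Reactants: 1 1-(6-hydroxy-2,3,4-trimethoxyphenyl)ethan-1-one
Product: 2 1-(2,6-dihydroxy-3,4-dimethoxyphenyl)ethan-1-one
Conditions: BCl3 (3 equiv), CH2Cl2, −78 → 0 °C; aq. work-up
Reagents that add atoms: none
Why: Chelation-controlled ether cleavage: boron held on the ketone oxygen delivers chloride only to the methyl of the methoxy group ortho to the acyl group, the two remote methoxy groups lying outside the six-membered chelate.

**Step 2**
Reactants: 2 1-(2,6-dihydroxy-3,4-dimethoxyphenyl)ethan-1-one
Product: 3 1-[3,4-dimethoxy-2,6-bis(methoxymethoxy)phenyl]ethan-1-one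
Conditions: NaH (2.5 equiv), MOMCl (2.5 equiv), DMF, 0 °C → rt
Reagents that add atoms: chloromethyl methyl ether, COCCl
Why: Williamson-type O-alkylation of both sodium phenoxides with the reactive chloromethyl ether masks the acidic, chelating phenols for the basic and organometallic steps that follow.

**Step 3**
Reactants: 3 1-[3,4-dimethoxy-2,6-bis(methoxymethoxy)phenyl]ethan-1-one; 4 benzaldehyde
Product: 5 (2E)-1-[3,4-dimethoxy-2,6-bis(methoxymethoxy)phenyl]-3-phenylprop-2-en-1-one
Conditions: KOH (0.5 equiv, aq.), EtOH, rt
Reagents that add atoms: none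
Why: Claisen–Schmidt aldol condensation: the methyl ketone enolate adds to non-enolisable benzaldehyde and E1cB dehydration gives the conjugated E-enone, the thermodynamic geometry; with both phenols masked no flavanone can form.

**Step 4**
Reactants: 5 (2E)-1-[3,4-dimethoxy-2,6-bis(methoxymethoxy)phenyl]-3-phenylprop-2-en-1-one; 6 methyl vinyl ketone
Product: 7 1-[(1S,2S,3R)-2-{[3,4-dimethoxy-2,6-bis(methoxymethoxy)phenyl]carbonyl}-3-phenylcyclobutyl]ethan-1-one
Conditions: Ru(bpy)3Cl2 (5 mol%), Eu(OTf)3 (10 mol%), chiral amino-amide Schiff-base ligand (20 mol%), i-Pr2NEt (2 equiv), 6 (5 equiv), MeCN, visible light, rt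
Reagents that add atoms: none
Why: Photoredox radical-anion crossed [2+2] cycloaddition of an aryl enone with a vinyl ketone under chiral Lewis acid control: the europium-bound cinnamoyl ketone is reduced, its benzylic beta-carbon adds to the CH2 terminus of 6 on the face left open by the ligand (setting the R benzylic carbon), and the alpha-keto radical then closes onto the enolate carbon, so the two acyl-bearing carbons become adjacent and the substituents all-trans.

**Step 5**
Reactants: 7 1-[(1S,2S,3R)-2-{[3,4-dimethoxy-2,6-bis(methoxymethoxy)phenyl]carbonyl}-3-phenylcyclobutyl]ethan-1-one; 8 prenyl bromide (1-bromo-3-methylbut-2-ene)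
Product: 9 1-[(1S,2S,3R)-2-{[3,4-dimethoxy-2,6-bis(methoxymethoxy)phenyl]carbonyl}-3-phenylcyclobutyl]-5-methylhex-4-en-1-one
Conditions: LiN(i-Pr)2 (1.05 equiv), THF, −78 °C; then 8, DMPU, −78 → −30 °C
Reagents that add atoms: none
Why: Kinetic enolate alkylation: the amide base removes a proton from the unhindered acetyl methyl group faster than from either ring methine, and SN2 attack on the allylic bromide adds the prenyl unit without touching the ring stereocenters.

**Step 6**
Reactants: 9 1-[(1S,2S,3R)-2-{[3,4-dimethoxy-2,6-bis(methoxymethoxy)phenyl]carbonyl}-3-phenylcyclobutyl]-5-methylhex-4-en-1-one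
Product: 10 (1Z)-1-[(1S,2S,3R)-2-{[3,4-dimethoxy-2,6-bis(methoxymethoxy)phenyl]carbonyl}-3-phenylcyclobutyl]-5-methylhexa-1,4-dien-1-yl trifluoromethanesulfonate
Conditions: KN(SiMe3)2 (1.1 equiv), THF, −78 °C; PhNTf2, −78 → 0 °C; aq. NH4Cl
Reagents that add atoms: N-phenylbis(trifluoromethanesulfonimide), O=S(=O)(N(c1ccccc1)S(=O)(=O)C(F)(F)F)C(F)(F)F
Why: Regio- and stereoselective enolisation with O-sulfonylation: the potassium amide deprotonates the less hindered alpha-methylene under kinetic control to the Z(O)-enolate (chain cis to oxygen, as expected for a ketone with a branched alpha′ substituent), which the triflimide traps on oxygen.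

**Step 7**
Reactants: 10 (1Z)-1-[(1S,2S,3R)-2-{[3,4-dimethoxy-2,6-bis(methoxymethoxy)phenyl]carbonyl}-3-phenylcyclobutyl]-5-methylhexa-1,4-dien-1-yl trifluoromethanesulfonate
Product: 11 [3,4-dimethoxy-2,6-bis(methoxymethoxy)phenyl]{(1R,2S,4R)-2-[(2E)-6-methylhepta-2,5-dien-2-yl]-4-phenylcyclobutyl}methanone
Conditions: MeZnCl (2 equiv), Pd(PPh3)4 (5 mol%), THF, 40 °C
Reagents that add atoms: methylzinc chloride, C[Zn]Cl
Why: Negishi cross-coupling: oxidative addition of zerovalent palladium into the enol triflate, transmetalation and reductive elimination all retain alkene geometry, so the Z-triflate gives the E-trisubstituted alkene (chain trans to the ring); both ketones and the acetals tolerate the organozinc.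

**Step 8**
Reactants: 11 [3,4-dimethoxy-2,6-bis(methoxymethoxy)phenyl]{(1R,2S,4R)-2-[(2E)-6-methylhepta-2,5-dien-2-yl]-4-phenylcyclobutyl}methanone
Product: 12 (2,6-dihydroxy-3,4-dimethoxyphenyl){(1R,2S,4R)-2-[(2E)-6-methylhepta-2,5-dien-2-yl]-4-phenylcyclobutyl}methanone
Conditions: HCl (2 M), MeOH, 0 °C → rt
Reagents that add atoms: none
Why: Acid-catalysed acetal exchange (methanolysis), assisted by the neighbouring carbonyl, removes both methoxymethyl groups under conditions too mild to ionise the cyclobutane or hydrate the trisubstituted alkenes.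

**Step 9**
Reactants: 12 (2,6-dihydroxy-3,4-dimethoxyphenyl){(1R,2S,4R)-2-[(2E)-6-methylhepta-2,5-dien-2-yl]-4-phenylcyclobutyl}methanone
Product: 14 (2,6-dihydroxy-3,4-dimethoxyphenyl)[(1R,2S,6R)-3-methyl-2-(3-methylbut-2-en-1-yl)-6-phenylcyclohex-3-en-1-yl]methanone, via enolate–allyl cation zwitterion 13 (not isolated)
Conditions: Sc(OTf)3 (20 mol%), 2,6-di-tert-butyl-4-methylpyridine (25 mol%), CH2Cl2–MeNO2 (4:1), −20 °C → rt
Reagents that add atoms: none
Why: Proposed new method: unligated Sc(OTf)3 binds 12 as a six-membered phenoxide–ketone chelate and heterolyses the cyclobutane bond between the aroyl-bearing and the dienyl-bearing carbon, which is both alpha to the activated carbonyl and allylic, giving contact ion pair 13 (scandium Z-enolate and 1,3-dialkyl-2-methylallyl cation); the enolate carbon then bonds to the far allyl terminus, so the two side-chain alkene carbons enter the ring in a net suprafacial [1,3] carbon shift driven by release of the four-ring strain. The closest known reaction types are the thermal and cation-radical vinylcyclobutane-to-cyclohexene rearrangements, the Lewis-acid opening of donor–acceptor cyclobutanes to 1,4-zwitterions, and the Lewis-acid conversion of kinetic cationic [2+2] adducts of dienes into their [4+2] isomers. The six-membered ring closes by a 6-(enolexo)-endo-trig attack on the allyl cation terminus, and allylic 1,2-strain from the methyl on the central allyl carbon turns the ring CH2 toward that terminus, so the U-shaped cation needed for closure is the one that forms. C1 is set by the benzylic stereocenter C6: in the Z-enolate the C6–H lies in the enolate plane (allylic 1,3-strain), so the tethered cation bonds anti to phenyl and the aroyl group ends trans to phenyl, which should also be the thermodynamic result at this epimerisable center. C2 is set by the E geometry of the allyl terminus fixed in step 7 together with the compact endo ion pair, in which the enolate oxygen and scandium stay over the cationic carbon they left (the boat-like topology of an endo [4+2] addition), placing the prenyl group cis to the aroyl group. The step needs closure at the distal terminus over return to the cyclobutane or O-attack to a dihydropyran (both should revert under the Lewis acid and drain to the strain-free ketone), and collapse of the ion pair faster than fragmentation to chalcone and triene, which would erode enantiopurity; the low temperature, the weakly polar non-nucleophilic medium and the hindered base that removes TfOH (sparing both trisubstituted alkenes) serve this.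

**Compound list**
1 | 1-(6-hydroxy-2,3,4-trimethoxyphenyl)ethan-1-one | COc1cc(O)c(C(C)=O)c(OC)c1OC | starting material
2 | 1-(2,6-dihydroxy-3,4-dimethoxyphenyl)ethan-1-one | COc1cc(O)c(C(C)=O)c(O)c1OC | intermediate
3 | 1-[3,4-dimethoxy-2,6-bis(methoxymethoxy)phenyl]ethan-1-one | COCOc1cc(OC)c(OC)c(OCOC)c1C(C)=O | intermediate
4 | benzaldehyde | O=Cc1ccccc1 | starting material
5 | (2E)-1-[3,4-dimethoxy-2,6-bis(methoxymethoxy)phenyl]-3-phenylprop-2-en-1-one | COCOc1cc(OC)c(OC)c(OCOC)c1C(=O)/C=C/c1ccccc1 | intermediate
6 | methyl vinyl ketone (but-3-en-2-one) | C=CC(C)=O | starting material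
7 | 1-[(1S,2S,3R)-2-{[3,4-dimethoxy-2,6-bis(methoxymethoxy)phenyl]carbonyl}-3-phenylcyclobutyl]ethan-1-one | COCOc1cc(OC)c(OC)c(OCOC)c1C(=O)[C@H]1[C@H](c2ccccc2)C[C@@H]1C(C)=O | intermediate
8 | prenyl bromide (1-bromo-3-methylbut-2-ene) | CC(C)=CCBr | starting material
9 | 1-[(1S,2S,3R)-2-{[3,4-dimethoxy-2,6-bis(methoxymethoxy)phenyl]carbonyl}-3-phenylcyclobutyl]-5-methylhex-4-en-1-one | COCOc1cc(OC)c(OC)c(OCOC)c1C(=O)[C@H]1[C@H](c2ccccc2)C[C@@H]1C(=O)CCC=C(C)C | intermediate
10 | (1Z)-1-[(1S,2S,3R)-2-{[3,4-dimethoxy-2,6-bis(methoxymethoxy)phenyl]carbonyl}-3-phenylcyclobutyl]-5-methylhexa-1,4-dien-1-yl trifluoromethanesulfonate | COCOc1cc(OC)c(OC)c(OCOC)c1C(=O)[C@H]1[C@H](c2ccccc2)C[C@@H]1/C(OS(=O)(=O)C(F)(F)F)=C/CC=C(C)C | intermediate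
11 | [3,4-dimethoxy-2,6-bis(methoxymethoxy)phenyl]{(1R,2S,4R)-2-[(2E)-6-methylhepta-2,5-dien-2-yl]-4-phenylcyclobutyl}methanone | COCOc1cc(OC)c(OC)c(OCOC)c1C(=O)[C@H]1[C@H](c2ccccc2)C[C@@H]1/C(C)=C/CC=C(C)C | intermediate
12 | (2,6-dihydroxy-3,4-dimethoxyphenyl){(1R,2S,4R)-2-[(2E)-6-methylhepta-2,5-dien-2-yl]-4-phenylcyclobutyl}methanone | COc1cc(O)c(C(=O)[C@H]2[C@H](c3ccccc3)C[C@@H]2/C(C)=C/CC=C(C)C)c(O)c1OC | intermediate
13 | enolate–allyl cation zwitterion (scandium on the enolate and phenol oxygens, drawn metal-free, one resonance form) | COc1cc(O)c(/C([O-])=C/[C@H](c2ccccc2)C/C=C(C)\[CH+]CC=C(C)C)c(O)c1OC | intermediate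
14 | (2,6-dihydroxy-3,4-dimethoxyphenyl)[(1R,2S,6R)-3-methyl-2-(3-methylbut-2-en-1-yl)-6-phenylcyclohex-3-en-1-yl]methanone | COc1cc(O)c(C(=O)[C@@H]2[C@H](CC=C(C)C)C(C)=CC[C@H]2c2ccccc2)c(O)c1OC | target

**Step count and risks**
Total step count: 9. Longest linear sequence: 9 (steps 1–9 from ketone 1).

The three steps most likely to fail:

Step 9 (proposed new method). The ion pair may fragment to chalcone and triene and recombine without control, losing enantiopurity; the allyl cation may lose a proton to a triene; or ionisation may not occur under catalytic scandium. Fallback by known chemistry: set out from chalcone 5 and remove both acetals with HCl in MeOH to give (2E)-1-(2,6-dihydroxy-3,4-dimethoxyphenyl)-3-phenylprop-2-en-1-one F1. Then run the endo-selective Diels–Alder reaction of this 2′-hydroxychalcone with (E)-β-ocimene under a chiral borate made from B(OPh)3 and an axially chiral biaryl diol (matched antipode). This comes back to the route at 14.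

Step 4. The β-phenyl radical anion is delocalised and the ketone is flanked by two ortho substituents, so addition to 6 may be slow against reductive homodimerisation, and facial selectivity at the europium center may be poor. Fallback: set out from 5 and 6 under the achiral radical-anion conditions (Ru(bpy)3Cl2, LiBF4, i-Pr2NEt, visible light) to give racemic material, that is 7 together with its enantiomer 1-[(1R,2R,3S)-2-{[3,4-dimethoxy-2,6-bis(methoxymethoxy)phenyl]carbonyl}-3-phenylcyclobutyl]ethan-1-one F2. Separate the two by preparative chromatography on a chiral stationary phase and come back to the route at 7.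

Step 6. Enolisation may occur at a ring methine, or give the E(O)-enolate, which would end as the Z alkene and the wrong C2 configuration after step 9. Fallback that builds the alkene by allylic transposition: set out from 7 and add CH2=CHMgBr with CeCl3 at −78 °C to the acetyl group (the hindered aryl ketone should not react) to give 2-[(1S,2S,3R)-2-{[3,4-dimethoxy-2,6-bis(methoxymethoxy)phenyl]carbonyl}-3-phenylcyclobutyl]but-3-en-2-ol F3 as a carbinol epimer mixture. Acetylate it (Ac2O, DMAP) to 2-[(1S,2S,3R)-2-{[3,4-dimethoxy-2,6-bis(methoxymethoxy)phenyl]carbonyl}-3-phenylcyclobutyl]but-3-en-2-yl acetate F4. Then carry out an anti-SN2′ substitution with the cuprate from 2-methylprop-1-enylmagnesium bromide and CuBr·SMe2; this should give mainly the E-trisubstituted alkene, with any Z isomer removed by chromatography, and comes back to the route at 11.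

**Further compounds**
F1 | step 9 | (2E)-1-(2,6-dihydroxy-3,4-dimethoxyphenyl)-3-phenylprop-2-en-1-one | COc1cc(O)c(C(=O)/C=C/c2ccccc2)c(O)c1OC
F2 | step 4 | 1-[(1R,2R,3S)-2-{[3,4-dimethoxy-2,6-bis(methoxymethoxy)phenyl]carbonyl}-3-phenylcyclobutyl]ethan-1-one | COCOc1cc(OC)c(OC)c(OCOC)c1C(=O)[C@@H]1[C@@H](c2ccccc2)C[C@H]1C(C)=O
F3 | step 6 | 2-[(1S,2S,3R)-2-{[3,4-dimethoxy-2,6-bis(methoxymethoxy)phenyl]carbonyl}-3-phenylcyclobutyl]but-3-en-2-ol (carbinol epimers) | COCOc1cc(OC)c(OC)c(OCOC)c1C(=O)[C@H]1[C@H](c2ccccc2)C[C@@H]1C(C)(O)C=C
F4 | step 6 | 2-[(1S,2S,3R)-2-{[3,4-dimethoxy-2,6-bis(methoxymethoxy)phenyl]carbonyl}-3-phenylcyclobutyl]but-3-en-2-yl acetate (carbinol epimers) | COCOc1cc(OC)c(OC)c(OCOC)c1C(=O)[C@H]1[C@H](c2ccccc2)C[C@@H]1C(C)(OC(C)=O)C=C
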